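**Plan**

- Numbering: ring atoms as in the name of 19 (C1 carries CH2OH, C8 is the stereocentre, side-chain atoms are primed). The retrosynthesis cuts the ring at C13–C14, then C1–C2, C4–C5, C5=C6 and C7–C8, then C5'=C6' and C3'–C4' of the side chain, down to geranyl bromide.
- Enabling feature: C13 and C14 are the two allylic CH2 groups of the ring 1,5-diene C11=C12–C13–C14–C1=C2, and C1 also carries the oxidised carbon. At ester level, C2=C1(CO2Me)–C14 is what an SN2' attack on a Morita–Baylis–Hillman acetate leaves, and C13 can hold a PhSO2-stabilised allyl carbanion.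
- One event therefore closes the only ring, makes C13–C14, creates the C1=C2 alkene with its geometry and delivers the C1 substituent. The helpers (PhSO2, acetate, ester level) are taken out in steps 12–14.
- Forward: geranyl phenyl sulfone (C9–C13, 11E in place) → side-chain carbinol → Johnson–Claisen (C7–C8) → Z-iodoalkene → B-alkyl Suzuki (C4–C5) → aldehyde → Baylis–Hillman acetate → ring closure → reduction → desulfonylation.
- Stereochemistry: C8 (R) by 1,3-chirality transfer in the chair Claisen from an (R)-carbinol set by catalytic asymmetric allylboration; 2'E from the same chair; 5Z from an iodo-Wittig plus retentive coupling; 11E from the geranyl unit; 1E from the elimination in the ring-closing step.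

Key step: step 12

Remark: the carbinol carbon of 13 and 14 (future C2) and the sulfonyl-bearing carbon of 15–18 (C13) arise as epimer mixtures; both centres are erased later (steps 12 and 14), so they are left undefined in names and SMILES.

**Step 1**
Reactants: 1 geranyl bromide
Product: 2 geranyl phenyl sulfone {[(2E)-3,7-dimethylocta-2,6-dien-1-yl]sulfonyl}benzene
Conditions: PhSO2Na, DMF, rt
Reagents that add atoms: sodium benzenesulfinate, [Na+].[O-]S(=O)c1ccccc1
Why: SN2 S-alkylation of the sulfinate by the primary allylic bromide should give the allyl sulfone without allylic transposition and with the E alkene kept.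

**Step 2**
Reactants: 2 geranyl phenyl sulfone
Product: 4 (2E,6E)-2,6-dimethyl-8-(phenylsulfonyl)octa-2,6-dienal, via allylic alcohol 3 (not isolated)
Conditions: SeO2 (cat.), t-BuOOH, salicylic acid (cat.), CH2Cl2, rt; crude 3 then MnO2, CH2Cl2, rt
Reagents that add atoms: tert-butyl hydroperoxide, CC(C)(C)OO; selenium dioxide, O=[Se]=O (oxygen relay)
Why: Riley allylic oxidation (ene reaction, then [2,3]-shift) should attack the E-methyl of the electron-richer terminal alkene, the other alkene being deactivated by the sulfonyl group, and MnO2 then oxidises only the allylic alcohol to the enal.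

**Step 3**
Reactants: 4 (2E,6E)-2,6-dimethyl-8-(phenylsulfonyl)octa-2,6-dienal
Product: 5 (4R,5E,9E)-5,9-dimethyl-11-(phenylsulfonyl)undeca-1,5,9-trien-4-ol
Conditions: allylB(pin), (R)-TRIP [(R)-3,3'-bis(2,4,6-triisopropylphenyl)-1,1'-binaphthyl-2,2'-diyl hydrogen phosphate, 5 mol %], toluene, −30 °C
Reagents that add atoms: allylboronic acid pinacol ester, C=CCB1OC(C)(C)C(C)(C)O1
Why: Chiral phosphoric acid-catalysed allylboration through a chair six-membered transition state should deliver allyl to the Re face of the conjugated aldehyde and set the carbinol centre as R.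

**Step 4**
Reactants: 5 (4R,5E,9E)-5,9-dimethyl-11-(phenylsulfonyl)undeca-1,5,9-trien-4-ol
Product: 6 (5R,6E,10E)-2,6,10-trimethyl-12-(phenylsulfonyl)dodeca-2,6,10-trien-5-ol
Conditions: 2-methylbut-2-ene (excess), second-generation Grubbs catalyst RuCl2(=CHPh)(H2IMes)(PCy3) (5 mol %), CH2Cl2, 40 °C
Reagents that add atoms: 2-methylbut-2-ene, CC=C(C)C
Why: Olefin cross-metathesis of the only monosubstituted alkene with excess 2-methylbut-2-ene should build the prenyl terminus, leaving the trisubstituted alkenes and the carbinol centre untouched.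

**Step 5**
Reactants: 6 (5R,6E,10E)-2,6,10-trimethyl-12-(phenylsulfonyl)dodeca-2,6,10-trien-5-ol
Product: 8 ethyl (3R,4E)-4,8-dimethyl-3-[(3E)-3-methyl-5-(phenylsulfonyl)pent-3-en-1-yl]nona-4,7-dienoate, via mixed ketene acetal 7 (not isolated)
Conditions: MeC(OEt)3, EtCO2H (cat.), 140 °C, EtOH distilled off
Reagents that add atoms: triethyl orthoacetate, CCOC(C)(OCC)OCC
Why: Johnson–Claisen rearrangement through a chair transition state with the prenyl-bearing CH2 of the carbinol carbon equatorial should transfer the (R)-carbinol chirality suprafacially across the E alkene to the new tertiary centre (R, future C8) and form the E trisubstituted side-chain alkene.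

**Step 6**
Reactants: 8 ethyl (3R,4E)-4,8-dimethyl-3-[(3E)-3-methyl-5-(phenylsulfonyl)pent-3-en-1-yl]nona-4,7-dienoate
Product: 9 (3R,4E)-4,8-dimethyl-3-[(3E)-3-methyl-5-(phenylsulfonyl)pent-3-en-1-yl]nona-4,7-dienal
Conditions: i-Bu2AlH (1.1 equiv), CH2Cl2, −78 °C; aq. potassium sodium tartrate
Reagents that add atoms: none
Why: Partial ester reduction with one equivalent of i-Bu2AlH at low temperature should stop at the aluminium hemiacetal and release the aldehyde on work-up, the sulfone and alkenes being inert.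

**Step 7**
Reactants: 9 (3R,4E)-4,8-dimethyl-3-[(3E)-3-methyl-5-(phenylsulfonyl)pent-3-en-1-yl]nona-4,7-dienal
Product: 10 {[(2E,6R,7E)-6-[(2Z)-3-iodobut-2-en-1-yl]-3,7,11-trimethyldodeca-2,7,10-trien-1-yl]sulfonyl}benzene
Conditions: [Ph3PCH2CH3]I, n-BuLi, THF; I2, −78 °C; NaN(SiMe3)2, −20 °C; then 9, −78 °C
Reagents that add atoms: ethyltriphenylphosphonium iodide, CC[P+](c1ccccc1)(c1ccccc1)c1ccccc1.[I-]; iodine, II
Why: Stork–Zhao-type Wittig olefination with the α-iodoethylidene ylide is kinetically Z-selective, so iodine should end cis to the chain, and the ylide is a weaker base than the allyl sulfone anion it would have to form.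

**Step 8**
Reactants: 10 {[(2E,6R,7E)-6-[(2Z)-3-iodobut-2-en-1-yl]-3,7,11-trimethyldodeca-2,7,10-trien-1-yl]sulfonyl}benzene
Product: 11 {[(2E,6R,7E)-6-[(2Z)-6,6-diethoxy-3-methylhex-2-en-1-yl]-3,7,11-trimethyldodeca-2,7,10-trien-1-yl]sulfonyl}benzene
Conditions: 9-BBN, 3,3-diethoxyprop-1-ene, THF, rt; then 10, PdCl2(dppf) (5 mol %), AsPh3, Cs2CO3, DMF/H2O, rt
Reagents that add atoms: 3,3-diethoxyprop-1-ene (used as its 9-BBN adduct), C=CC(OCC)OCC
Why: B-alkyl Suzuki–Miyaura coupling proceeds with retention at the alkenyl iodide, so the new chain should end cis to the allylic CH2 (future 5Z), and the carbonate base does not touch the sulfone.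

**Step 9**
Reactants: 11 {[(2E,6R,7E)-6-[(2Z)-6,6-diethoxy-3-methylhex-2-en-1-yl]-3,7,11-trimethyldodeca-2,7,10-trien-1-yl]sulfonyl}benzene
Product: 12 (4Z,7R,8E)-4,8,12-trimethyl-7-[(3E)-3-methyl-5-(phenylsulfonyl)pent-3-en-1-yl]trideca-4,8,11-trienal
Conditions: PPTS, acetone/H2O, 50 °C
Reagents that add atoms: water, O
Why: Acid-catalysed acetal hydrolysis should free the aldehyde under conditions too mild to move or isomerise the trisubstituted alkenes.

**Step 10**
Reactants: 12 (4Z,7R,8E)-4,8,12-trimethyl-7-[(3E)-3-methyl-5-(phenylsulfonyl)pent-3-en-1-yl]trideca-4,8,11-trienal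
Product: 13 methyl (3RS,6Z,9R,10E)-3-hydroxy-6,10,14-trimethyl-2-methylidene-9-[(3E)-3-methyl-5-(phenylsulfonyl)pent-3-en-1-yl]pentadeca-6,10,13-trienoate
Conditions: methyl acrylate (excess), DABCO (1 equiv), MeOH (cat.), rt, several days
Reagents that add atoms: methyl acrylate, C=CC(=O)OC
Why: Morita–Baylis–Hillman reaction (amine conjugate addition, aldol, elimination) should join the acrylate α-carbon to the aldehyde; the new carbinol centre is uncontrolled and is erased in step 12.

**Step 11**
Reactants: 13 methyl (3RS,6Z,9R,10E)-3-hydroxy-6,10,14-trimethyl-2-methylidene-9-[(3E)-3-methyl-5-(phenylsulfonyl)pent-3-en-1-yl]pentadeca-6,10,13-trienoate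
Product: 14 methyl (3RS,6Z,9R,10E)-3-acetoxy-6,10,14-trimethyl-2-methylidene-9-[(3E)-3-methyl-5-(phenylsulfonyl)pent-3-en-1-yl]pentadeca-6,10,13-trienoate
Conditions: Ac2O, pyridine, DMAP (cat.), CH2Cl2, 0 °C
Reagents that add atoms: acetic anhydride, CC(=O)OC(C)=O
Why: DMAP-catalysed O-acetylation should turn the hydroxyl into the leaving group needed for the SN2' step.

**Step 12**
Reactants: 14 methyl (3RS,6Z,9R,10E)-3-acetoxy-6,10,14-trimethyl-2-methylidene-9-[(3E)-3-methyl-5-(phenylsulfonyl)pent-3-en-1-yl]pentadeca-6,10,13-trienoate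
Product: 17 methyl (1E,5Z,8R,11E,13RS)-5,11-dimethyl-8-[(2E)-6-methylhepta-2,5-dien-2-yl]-13-(phenylsulfonyl)cyclotetradeca-1,5,11-triene-1-carboxylate, via lithio sulfone 15 (not isolated), via macrocyclic ester enolate 16 (not isolated)
Conditions: LiN(SiMe3)2 (1.05 equiv), THF (0.002 M), −78 °C to 0 °C
Reagents that add atoms: none
Why: LiN(SiMe3)2 should remove only the allylic α-sulfonyl proton to give lithio sulfone 15, whose α-carbon (C13) adds to the unsubstituted acrylate CH2 (C14) to give ester enolate 16, which expels acetate from C2 (E1cB) and leaves the C1=C2 alkene, an overall intramolecular SN2' substitution. The closest known reactions are the addition–elimination of stabilised carbanions to Morita–Baylis–Hillman acetates and the sulfone-carbanion macrocyclisations used for cembranoids. The 14-membered ring closes in a 14-endo-trig conjugate addition, run at high dilution to suppress oligomers. The only new stereocentre, C13, is uncontrolled and is removed in step 14, while C8 carries no acidic hydrogen and is untouched. The step needs α- over γ-attack of the allyl anion (secured by the sulfonyl group and the fully substituted γ-carbon), attack at the terminal CH2 and not at the acetoxy carbon (the CH2 is the unhindered Michael terminus), and the 1E geometry, which should follow from the elimination conformer that keeps the C3 chain away from the ester group, as is usual for ester-type Baylis–Hillman acetates.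

**Step 13**
Reactants: 17 methyl (1E,5Z,8R,11E,13RS)-5,11-dimethyl-8-[(2E)-6-methylhepta-2,5-dien-2-yl]-13-(phenylsulfonyl)cyclotetradeca-1,5,11-triene-1-carboxylate
Product: 18 [(1E,5Z,8R,11E,13RS)-5,11-dimethyl-8-[(2E)-6-methylhepta-2,5-dien-2-yl]-13-(phenylsulfonyl)cyclotetradeca-1,5,11-trien-1-yl]methanol
Conditions: i-Bu2AlH (2.5 equiv), CH2Cl2, −78 °C; aq. potassium sodium tartrate
Reagents that add atoms: none
Why: 1,2-Reduction of the unsaturated ester by i-Bu2AlH should give the allylic alcohol without touching the sulfone or moving the alkenes.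

**Step 14**
Reactants: 18 [(1E,5Z,8R,11E,13RS)-5,11-dimethyl-8-[(2E)-6-methylhepta-2,5-dien-2-yl]-13-(phenylsulfonyl)cyclotetradeca-1,5,11-trien-1-yl]methanol
Product: 19 [(1E,5Z,8R,11E)-5,11-dimethyl-8-[(2E)-6-methylhepta-2,5-dien-2-yl]cyclotetradeca-1,5,11-trien-1-yl]methanol
Conditions: PdCl2(dppp) (5 mol %), LiBHEt3 (4 equiv), THF, 0 °C
Reagents that add atoms: none
Why: Palladium-catalysed reductive desulfonylation (Tsuji–Trost-type ionisation of the allylic sulfone, then hydride delivery to the less substituted allyl terminus) should replace PhSO2 by H with the 11E alkene kept in place, the lithium alkoxide of the allylic alcohol not being ionised.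

**Compound list**

1 | geranyl bromide, (2E)-1-bromo-3,7-dimethylocta-2,6-diene | CC(C)=CCC/C(C)=C/CBr | starting material
2 | geranyl phenyl sulfone, {[(2E)-3,7-dimethylocta-2,6-dien-1-yl]sulfonyl}benzene | CC(C)=CCC/C(C)=C/CS(=O)(=O)c1ccccc1 | intermediate
3 | (2E,6E)-2,6-dimethyl-8-(phenylsulfonyl)octa-2,6-dien-1-ol | OC/C(C)=C/CC/C(C)=C/CS(=O)(=O)c1ccccc1 | intermediate (not isolated)
4 | (2E,6E)-2,6-dimethyl-8-(phenylsulfonyl)octa-2,6-dienal | O=C/C(C)=C/CC/C(C)=C/CS(=O)(=O)c1ccccc1 | intermediate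
5 | (4R,5E,9E)-5,9-dimethyl-11-(phenylsulfonyl)undeca-1,5,9-trien-4-ol | C=CC[C@@H](O)/C(C)=C/CC/C(C)=C/CS(=O)(=O)c1ccccc1 | intermediate
6 | (5R,6E,10E)-2,6,10-trimethyl-12-(phenylsulfonyl)dodeca-2,6,10-trien-5-ol | CC(C)=CC[C@@H](O)/C(C)=C/CC/C(C)=C/CS(=O)(=O)c1ccccc1 | intermediate
7 | mixed ketene acetal, the 1-ethoxyvinyl ether of 6 | C=C(OCC)O[C@H](CC=C(C)C)/C(C)=C/CC/C(C)=C/CS(=O)(=O)c1ccccc1 | intermediate (not isolated)
8 | ethyl (3R,4E)-4,8-dimethyl-3-[(3E)-3-methyl-5-(phenylsulfonyl)pent-3-en-1-yl]nona-4,7-dienoate | CC(C)=CC/C=C(\C)[C@@H](CC(=O)OCC)CC/C(C)=C/CS(=O)(=O)c1ccccc1 | intermediate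
9 | (3R,4E)-4,8-dimethyl-3-[(3E)-3-methyl-5-(phenylsulfonyl)pent-3-en-1-yl]nona-4,7-dienal | CC(C)=CC/C=C(\C)[C@@H](CC=O)CC/C(C)=C/CS(=O)(=O)c1ccccc1 | intermediate
10 | {[(2E,6R,7E)-6-[(2Z)-3-iodobut-2-en-1-yl]-3,7,11-trimethyldodeca-2,7,10-trien-1-yl]sulfonyl}benzene | CC(C)=CC/C=C(\C)[C@@H](C/C=C(/C)I)CC/C(C)=C/CS(=O)(=O)c1ccccc1 | intermediate
11 | {[(2E,6R,7E)-6-[(2Z)-6,6-diethoxy-3-methylhex-2-en-1-yl]-3,7,11-trimethyldodeca-2,7,10-trien-1-yl]sulfonyl}benzene | CC(C)=CC/C=C(\C)[C@@H](C/C=C(/C)CCC(OCC)OCC)CC/C(C)=C/CS(=O)(=O)c1ccccc1 | intermediate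
12 | (4Z,7R,8E)-4,8,12-trimethyl-7-[(3E)-3-methyl-5-(phenylsulfonyl)pent-3-en-1-yl]trideca-4,8,11-trienal | CC(C)=CC/C=C(\C)[C@@H](C/C=C(/C)CCC=O)CC/C(C)=C/CS(=O)(=O)c1ccccc1 | intermediate
13 | methyl (3RS,6Z,9R,10E)-3-hydroxy-6,10,14-trimethyl-2-methylidene-9-[(3E)-3-methyl-5-(phenylsulfonyl)pent-3-en-1-yl]pentadeca-6,10,13-trienoate | CC(C)=CC/C=C(\C)[C@@H](C/C=C(/C)CCC(O)C(=C)C(=O)OC)CC/C(C)=C/CS(=O)(=O)c1ccccc1 | intermediate
14 | methyl (3RS,6Z,9R,10E)-3-acetoxy-6,10,14-trimethyl-2-methylidene-9-[(3E)-3-methyl-5-(phenylsulfonyl)pent-3-en-1-yl]pentadeca-6,10,13-trienoate | CC(C)=CC/C=C(\C)[C@@H](C/C=C(/C)CCC(OC(C)=O)C(=C)C(=O)OC)CC/C(C)=C/CS(=O)(=O)c1ccccc1 | intermediate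
15 | lithio sulfone, the α-sulfonyl allyl lithium derivative of 14 | CC(C)=CC/C=C(\C)[C@@H](C/C=C(/C)CCC(OC(C)=O)C(=C)C(=O)OC)CC/C(C)=C/[CH-]S(=O)(=O)c1ccccc1.[Li+] | intermediate (not isolated)
16 | macrocyclic ester enolate, lithium enolate of methyl (5Z,8R,11E)-2-acetoxy-5,11-dimethyl-8-[(2E)-6-methylhepta-2,5-dien-2-yl]-13-(phenylsulfonyl)cyclotetradeca-5,11-diene-1-carboxylate | CC(C)=CC/C=C(\C)[C@H]1C/C=C(/C)CCC(OC(C)=O)C(=C([O-])OC)CC(/C=C(\C)CC1)S(=O)(=O)c1ccccc1.[Li+] | intermediate (not isolated)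
17 | methyl (1E,5Z,8R,11E,13RS)-5,11-dimethyl-8-[(2E)-6-methylhepta-2,5-dien-2-yl]-13-(phenylsulfonyl)cyclotetradeca-1,5,11-triene-1-carboxylate | CC(C)=CC/C=C(\C)[C@H]1C/C=C(/C)CC/C=C(/C(=O)OC)CC(/C=C(\C)CC1)S(=O)(=O)c1ccccc1 | intermediate
18 | [(1E,5Z,8R,11E,13RS)-5,11-dimethyl-8-[(2E)-6-methylhepta-2,5-dien-2-yl]-13-(phenylsulfonyl)cyclotetradeca-1,5,11-trien-1-yl]methanol | CC(C)=CC/C=C(\C)[C@H]1C/C=C(/C)CC/C=C(/CO)CC(/C=C(\C)CC1)S(=O)(=O)c1ccccc1 | intermediate
19 | [(1E,5Z,8R,11E)-5,11-dimethyl-8-[(2E)-6-methylhepta-2,5-dien-2-yl]cyclotetradeca-1,5,11-trien-1-yl]methanol | CC(C)=CC/C=C(\C)[C@H]1C/C=C(/C)CC/C=C(/CO)CC/C=C(\C)CC1 | target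

**Step count**

Total: 14 steps. Longest linear sequence: 14 steps (fully linear from geranyl bromide).

**Steps most likely to fail**

Step 12 (ring closure). What may go wrong: intermolecular conjugate addition outrunning the 14-membered closure, acetyl transfer to the lithio sulfone, or an unselective elimination that gives both C1=C2 geometries. The fallback fixes the alkene geometry before the ring is closed. It sets out from alcohol 13, whose hydroxyl is replaced with allylic transposition by NBS/Me2S (Corey–Kim-type bromination) to give the thermodynamically preferred rearranged (2Z)-2-(bromomethyl) ester F1. This is cyclised by direct intramolecular SN2 alkylation of its lithio sulfone at the CH2Br carbon (LiN(SiMe3)2, THF, high dilution, −78 °C), the classical sulfone-carbanion/allylic bromide macrocyclisation. The route is rejoined at 17.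

Step 7 (Z-iodoalkene). What may go wrong: erosion of Z selectivity, quenching of the iodo ylide by the acidic allyl sulfone, or loss of iodine to give the plain olefin. The fallback builds the Z alkene from a stabilised phosphonate and adds the two missing carbons afterwards. It sets out from aldehyde 9: a Still–Gennari olefination (methyl 2-[bis(2,2,2-trifluoroethoxy)phosphoryl]propanoate, KN(SiMe3)2, 18-crown-6, THF, −78 °C) should give the Z enoate F2. Reduction with i-Bu2AlH gives the Z allylic alcohol F3, and CBr4/PPh3 the Z allylic bromide F4. Stille coupling with (Z)-tributyl(2-ethoxyvinyl)stannane (Pd2(dba)3, P(2-furyl)3, THF) gives the enol ether F5, and dilute aqueous acid hydrolyses it to aldehyde 12, where the route is rejoined (10 and 11 are bypassed).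

Step 3 (carbinol centre). What may go wrong: poor facial selectivity of the catalysed allyl transfer to this α-branched conjugated aldehyde, which would pass on as low enantiopurity at C8 after the Claisen step. The fallback replaces catalyst control by reagent control. It sets out from 4, which is treated with stoichiometric (+)-B-allyldiisopinocampheylborane (made from (+)-Ipc2BOMe of the (−)-α-pinene series and CH2=CHCH2MgBr) in Et2O at −78 °C, followed by NaBO3 work-up. This should add allyl to the same Re face and give 5, where the route is rejoined; no new compound is made (F0).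

**Further compounds**

F1 | step 12 | methyl (2Z,6Z,9R,10E)-2-(bromomethyl)-6,10,14-trimethyl-9-[(3E)-3-methyl-5-(phenylsulfonyl)pent-3-en-1-yl]pentadeca-2,6,10,13-tetraenoate | CC(C)=CC/C=C(\C)[C@@H](C/C=C(/C)CC/C=C(\CBr)C(=O)OC)CC/C(C)=C/CS(=O)(=O)c1ccccc1
F2 | step 7 | methyl (2Z,5R,6E)-2,6,10-trimethyl-5-[(3E)-3-methyl-5-(phenylsulfonyl)pent-3-en-1-yl]undeca-2,6,9-trienoate | CC(C)=CC/C=C(\C)[C@@H](C/C=C(/C)C(=O)OC)CC/C(C)=C/CS(=O)(=O)c1ccccc1
F3 | step 7 | (2Z,5R,6E)-2,6,10-trimethyl-5-[(3E)-3-methyl-5-(phenylsulfonyl)pent-3-en-1-yl]undeca-2,6,9-trien-1-ol | CC(C)=CC/C=C(\C)[C@@H](C/C=C(/C)CO)CC/C(C)=C/CS(=O)(=O)c1ccccc1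
F4 | step 7 | {[(2E,6R,7E)-6-[(2Z)-4-bromo-3-methylbut-2-en-1-yl]-3,7,11-trimethyldodeca-2,7,10-trien-1-yl]sulfonyl}benzene | CC(C)=CC/C=C(\C)[C@@H](C/C=C(/C)CBr)CC/C(C)=C/CS(=O)(=O)c1ccccc1
F5 | step 7 | {[(2E,6R,7E)-6-[(2Z,5Z)-6-ethoxy-3-methylhexa-2,5-dien-1-yl]-3,7,11-trimethyldodeca-2,7,10-trien-1-yl]sulfonyl}benzene | CC(C)=CC/C=C(\C)[C@@H](C/C=C(/C)C/C=C\OCC)CC/C(C)=C/CS(=O)(=O)c1ccccc1
F0 | step 3 | none | none
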